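**Plan**
- Retrosynthesis: the two aryl isopropyl ethers are cleaved last; ring B is opened at C7–C8 (Friedel–Crafts acylation); the lactone is opened at O–C19 (lactol oxidation after release of the C20 hydroxyl); C4 gives up C18 (enolate methylation) and C19 (Wittig homologation of a C4 ketone); the core is then cut at C9–C10 and C5–C6.
- Enabling feature (abietane numbering): quaternary C10 carries aryl carbon C9 of ring C and the C20 oxymethylene, and its neighbour C5 carries C6 next to C4. Ring A is therefore a cyclohexenone (C4 carbonyl, C5=C10, C20 arm on C10), ring C an aryl nucleophile and C6–C7 an iodoacetate.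
- Forward: ring C is made as an aryl bromide and ring A as a 3-(silyloxymethyl)cyclohexenone; one flask joins ring C, ring A and the C6–C7 arm; C19 and C18 are then placed on C4, the lactone ring is closed, ring B is closed last and the phenols are released.
- Stereochemistry: C10 comes from the chiral carbene–copper catalyst; C5 from alkylation anti to the new aryl group; C4 from α-face methylation anti to the axial C20 arm, checked by the lactol closure that only the cis C19/C20 isomer can undergo.

Key step: step 12

Remark: abietane numbering is used for every intermediate (C18 = methyl and C19 = carbonyl carbon on C4, C20 on C10; β = face of C20, α = face of H-5); Ar = 2,5-diisopropoxy-4-isopropyl-3-methoxyphenyl; L* = the known C1-symmetric 4,5-diphenylimidazolin-2-ylidene with N-(2,6-diethylphenyl) and N-(2-sulfonatophenyl) groups, made separately from 1,2-diphenylethylenediamine, and it is assumed that the ligand enantiomer giving 10R is fixed by a trial run, the antipode being equally accessible.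

**Route**

Step 1
Reactants: 1 2-isopropylphenol
Product: 2 2-isopropylanisole
Conditions: MeI, K2CO3, acetone, reflux
Reagents that add atoms: iodomethane, CI
Why: Williamson etherification of a mono-ortho-substituted phenoxide is reliable, and this oxygen becomes the 12-methoxy group that must outlast the other two ethers.

Step 2
Reactants: 2 2-isopropylanisole
Product: 5 3-isopropyl-2-methoxyphenol, via aryllithium 3 (not isolated), via dimethyl arylboronate 4 (not isolated)
Conditions: n-BuLi, TMEDA, Et2O, 0 °C → rt; B(OMe)3, −78 °C → rt; AcOH, 30% H2O2, 0 °C → rt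
Reagents that add atoms: hydrogen peroxide, OO
Why: Directed ortho-metalation at the only free position ortho to the methoxy group, borylation and oxidative boron-to-oxygen migration should install the oxygen that becomes O-11, the tertiary benzylic C–H of the isopropyl group not being lithiated competitively.

Step 3
Reactants: 5 3-isopropyl-2-methoxyphenol
Product: 6 6-bromo-3-isopropyl-2-methoxyphenol
Conditions: NBS, i-Pr2NH (10 mol %), CH2Cl2, 0 °C
Reagents that add atoms: N-bromosuccinimide, O=C1CCC(=O)N1Br
Why: Amine-mediated electrophilic bromination delivers bromine ortho to a free phenol through a hydrogen-bonded N-bromoamine, and the para position is further shielded by the flanking isopropyl group, so bromine should enter at the carbon that becomes C9.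

Step 4
Reactants: 6 6-bromo-3-isopropyl-2-methoxyphenol
Product: 7 5-bromo-2-isopropyl-3-methoxy-1,4-benzoquinone
Conditions: (KSO3)2NO, KH2PO4, H2O–acetone, rt
Reagents that add atoms: potassium nitrosodisulfonate, [K+].[K+].[O]N(S(=O)(=O)[O-])S(=O)(=O)[O-]
Why: Teuber oxidation of a phenol with both ortho positions blocked and the para position free can only give the para-quinone, which introduces the oxygen that becomes O-14.

Step 5
Reactants: 7 5-bromo-2-isopropyl-3-methoxy-1,4-benzoquinone
Product: 8 5-bromo-2-isopropyl-3-methoxybenzene-1,4-diol
Conditions: Na2S2O4, EtOAc–H2O, rt, argon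
Reagents that add atoms: none
Why: Dithionite reduction of a benzoquinone to its hydroquinone is general and leaves the aryl bromide untouched.

Step 6
Reactants: 8 5-bromo-2-isopropyl-3-methoxybenzene-1,4-diol
Product: 9 1-bromo-2,5-diisopropoxy-4-isopropyl-3-methoxybenzene
Conditions: 2-bromopropane, K2CO3, DMF, 60 °C, argon
Reagents that add atoms: 2-bromopropane, CC(C)Br
Why: Double Williamson O-alkylation with a secondary bromide under carbonate is standard for hindered hydroquinones, and isopropyl ethers are chosen because they withstand organolithium, aluminium and trifluoroacetic acid chemistry yet yield to BCl3 beside a methyl ether.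

Step 7
Reactants: 10 3-ethoxycyclohex-2-en-1-one; 11 (chloromethyl)isopropoxydimethylsilane
Product: 13 3-ethoxy-1-[(isopropoxydimethylsilyl)methyl]cyclohex-2-en-1-ol (racemic and used crude), via Grignard reagent 12 (not isolated)
Conditions: 11, Mg, THF, reflux; 10, 0 °C; aq. NH4Cl, 0 °C
Reagents that add atoms: none
Why: The Grignard reagent of this hydroxymethyl-anion equivalent adds 1,2 to the vinylogous ester (first half of a Stork–Danheiser transposition), and the carbinol stereocentre is lost in the next step.

Step 8
Reactants: 13 3-ethoxy-1-[(isopropoxydimethylsilyl)methyl]cyclohex-2-en-1-ol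
Product: 15 3-(hydroxymethyl)cyclohex-2-en-1-one, via diol 14 (not isolated)
Conditions: KF, KHCO3, 30% H2O2, THF–MeOH, rt; Na2S2O3 quench; 1 M HCl, THF, rt
Reagents that add atoms: hydrogen peroxide, OO; water, O
Why: Tamao–Fleming oxidation under buffered fluoride–peroxide conditions turns the C–Si bond into C–OH without touching the enol ether (oxidising before acid avoids Peterson elimination), and dilute acid then completes the Stork–Danheiser transposition to the conjugated enone.

Step 9
Reactants: 15 3-(hydroxymethyl)cyclohex-2-en-1-one
Product: 16 3-(tert-butyldimethylsilyloxymethyl)cyclohex-2-en-1-one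
Conditions: TBSCl, imidazole, CH2Cl2, 0 °C → rt
Reagents that add atoms: tert-butyldimethylsilyl chloride, CC(C)(C)[Si](C)(C)Cl
Why: Silylation of a primary allylic alcohol is routine, and a silyl ether is chosen for the C20 oxygen because it does not coordinate aluminium or copper in the next stage.

Step 10
Reactants: 17 tert-butyl bromoacetate
Product: 18 tert-butyl iodoacetate
Conditions: NaI, acetone, rt, dark
Reagents that add atoms: sodium iodide, [Na+].[I-]
Why: Finkelstein exchange driven by precipitation of NaBr gives the more reactive iodide needed to alkylate a hindered enolate at low temperature.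

Step 11
Reactants: 9 1-bromo-2,5-diisopropoxy-4-isopropyl-3-methoxybenzene
Product: 20 (2,5-diisopropoxy-4-isopropyl-3-methoxyphenyl)dimethylaluminium (used as the solution obtained), via aryllithium 19 (not isolated)
Conditions: t-BuLi (2 equiv), Et2O–pentane, −78 °C; Me2AlCl (hexanes), −78 °C → rt
Reagents that add atoms: dimethylaluminium chloride, C[Al](C)Cl
Why: Bromine–lithium exchange is faster than any deprotonation and the ortho alkoxy group stabilises the aryllithium, which undergoes salt metathesis with Me2AlCl to the mixed alane that transfers aryl in preference to methyl.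

Step 12
Reactants: 16 3-(tert-butyldimethylsilyloxymethyl)cyclohex-2-en-1-one; 20 (2,5-diisopropoxy-4-isopropyl-3-methoxyphenyl)dimethylaluminium; 18 tert-butyl iodoacetate
Product: 23 tert-butyl 2-[(1R,2R)-2-Ar-2-(tert-butyldimethylsilyloxymethyl)-6-oxocyclohexyl]acetate (Ar on C10 α; C20 arm and C6 arm β), via dimethylaluminium enolate 21 (not isolated), via lithium aluminate enolate 22 (not isolated)
Conditions: Cu(OTf)2 (5 mol %), [Ag(L*)]2 (2.5 mol %), 20 (2–3 equiv), THF, −78 → −30 °C; MeLi (1 equiv per Al), −78 → 0 °C; 18 (excess), DMPU, −78 → −20 °C; aq. NH4Cl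
Reagents that add atoms: none
Why: Divalent copper is reduced in the flask to monovalent copper, which binds L*, takes the aryl group from aluminium, complexes the enone and delivers the aryl group to C10 through a trivalent copper intermediate, leaving dimethylaluminium enolate 21; MeLi turns it into the more nucleophilic aluminate 22, which displaces iodide from 18 at C5. The closest known reaction type is the copper–carbene-catalysed asymmetric conjugate addition of aryl dimethylaluminium reagents to 3-substituted cyclohexenones, combined with alkylation of the aluminium enolate after activation by an alkyllithium. No ring is closed: the step forms only the C9–C10 and C5–C6 bonds. C10 is set by the catalyst (the ligand enantiomer selects the enone face), and C5 by the substrate, the electrophile entering anti to the aryl group on the adjacent quaternary carbon so that the C6 and C20 arms end up cis. The step needs 1,4- over 1,2-addition and aryl over methyl transfer, which copper catalysis and the faster transfer of the sp2 carbon secure, and alkylation at C5 rather than C3, which is secured because conjugate addition creates only the C4–C5 enolate and it is trapped cold before proton transfer. The β-carbon of 16 already carries the C20 arm as a non-coordinating silyl ether, and the single free arene position (C8) is kept for ring B.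

Step 13
Reactants: 23 tert-butyl 2-[(1R,2R)-2-Ar-2-(tert-butyldimethylsilyloxymethyl)-6-oxocyclohexyl]acetate
Product: 24 C4 methoxymethylidene compound (methyl enol ether of the C19 aldehyde; E/Z mixture; C5 and C10 as in 23)
Conditions: MeOCH2PPh3Cl, KN(SiMe3)2, THF, 0 °C → rt
Reagents that add atoms: (methoxymethyl)triphenylphosphonium chloride, [Cl-].COC[P+](c1ccccc1)(c1ccccc1)c1ccccc1
Why: Wittig olefination with the small, reactive methoxymethylene ylide in excess is the standard one-carbon homologation of hindered cyclohexanones and introduces C19, while C5 should keep its configuration because any enolisation occurs towards C3.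

Step 14
Reactants: 24 C4 methoxymethylidene compound
Product: 25 C4 formyl compound, tert-butyl 2-[2-Ar-2-(tert-butyldimethylsilyloxymethyl)-6-formylcyclohexyl]acetate (mixture of C4 epimers; C5 and C10 as in 23)
Conditions: TsOH·H2O (10 mol %), acetone–H2O (10:1), rt
Reagents that add atoms: water, O
Why: Enol ether hydrolysis proceeds by rate-limiting protonation at C4 under acidity mild enough for the neopentyl-type silyl ether and the tert-butyl ester, and the C4 epimer mixture is of no consequence because C4 becomes an enolate next.

Step 15
Reactants: 25 C4 formyl compound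
Product: 26 4α-methyl-4β-formyl compound, tert-butyl 2-[2-Ar-2-(tert-butyldimethylsilyloxymethyl)-6-formyl-6-methylcyclohexyl]acetate (formyl cis to the C20 arm)
Conditions: KOtBu (1.1 equiv), THF, 0 °C; MeI, 0 °C → rt
Reagents that add atoms: iodomethane, CI
Why: In this α-alkylation of an α-branched aldehyde enolate, the aldehyde is far more acidic than the tert-butyl ester and is deprotonated selectively, and methyl iodide should attack the exocyclic enolate from the α face, anti to the axial C20 arm on C10 in the chair that keeps Ar and the C6 arm equatorial, as in alkylations of 4-carbonyl podocarpane-type systems; any O-methylated material is 24 and returns to step 14.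

Step 16
Reactants: 26 4α-methyl-4β-formyl compound
Product: 27 19,20-lactol (bridged hemiacetal between C19 and O-C20; mixture of C19 anomers)
Conditions: HF·pyridine, pyridine, THF, 0 °C → rt
Reagents that add atoms: none
Why: Fluoride-mediated desilylation frees the C20 hydroxyl, which sits 1,3-diaxial to the C19 formyl group and should close spontaneously to the six-membered bridged hemiacetal, a closure open only to the desired C4 epimer.

Step 17
Reactants: 27 19,20-lactol
Product: 28 19,20-lactone carrying the tert-butyl acetate arm on C5
Conditions: Pr4N[RuO4] (5 mol %), NMO, 4 Å molecular sieves, CH2Cl2, rt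
Reagents that add atoms: none
Why: Ley–Griffith oxidation converts lactols into lactones under neutral conditions that the electron-rich arene and the tert-butyl ester tolerate.

Step 18
Reactants: 28 19,20-lactone carrying the tert-butyl acetate arm on C5
Product: 31 11,14-diisopropoxy-12-methoxy-7-oxoabieta-8,11,13-trien-19,20-olide, via carboxylic acid 29 (not isolated), via mixed anhydride 30 (not isolated)
Conditions: TFA, CH2Cl2, 0 °C → rt; evaporate; TFAA, CH2Cl2, 0 °C → rt
Reagents that add atoms: none
Why: Acidolysis of the tert-butyl ester and intramolecular Friedel–Crafts acylation through the mixed trifluoroacetic anhydride should close six-membered ring B at C8, the only unsubstituted arene carbon (ortho to O-14, para to the 12-methoxy group), with the trans A/B fusion already fixed by C5 and C10 and no free hydroxyl left to intercept the acylating agent.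

Step 19
Reactants: 31 11,14-diisopropoxy-12-methoxy-7-oxoabieta-8,11,13-trien-19,20-olide
Product: 32 (4S,5R,10R)-11,14-dihydroxy-12-methoxy-7-oxoabieta-8,11,13-trien-19,20-olide (target)
Conditions: BCl3, CH2Cl2, −78 → 0 °C; degassed aq. NaHCO3, argon
Reagents that add atoms: none
Why: In this selective Lewis-acid ether cleavage, BCl3 ionises aryl isopropyl ethers far faster than it demethylates aryl methyl ethers, the O-14 ether being further activated by chelation to the C7 ketone, so both phenols should be released with the 12-methoxy group and the lactone intact.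

**Compound list**

1 | 2-isopropylphenol | CC(C)c1ccccc1O | starting material
2 | 2-isopropylanisole | COc1ccccc1C(C)C | intermediate
3 | (3-isopropyl-2-methoxyphenyl)lithium | [Li]c1cccc(C(C)C)c1OC | intermediate (not isolated)
4 | dimethyl (3-isopropyl-2-methoxyphenyl)boronate | COB(OC)c1cccc(C(C)C)c1OC | intermediate (not isolated)
5 | 3-isopropyl-2-methoxyphenol | COc1c(O)cccc1C(C)C | intermediate
6 | 6-bromo-3-isopropyl-2-methoxyphenol | COc1c(O)c(Br)ccc1C(C)C | intermediate
7 | 5-bromo-2-isopropyl-3-methoxy-1,4-benzoquinone | O=C1C=C(Br)C(=O)C(OC)=C1C(C)C | intermediate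
8 | 5-bromo-2-isopropyl-3-methoxybenzene-1,4-diol | Oc1cc(Br)c(O)c(OC)c1C(C)C | intermediate
9 | 1-bromo-2,5-diisopropoxy-4-isopropyl-3-methoxybenzene | Brc1cc(OC(C)C)c(C(C)C)c(OC)c1OC(C)C | intermediate
10 | 3-ethoxycyclohex-2-en-1-one | CCOC1=CC(=O)CCC1 | starting material
11 | (chloromethyl)isopropoxydimethylsilane | CC(C)O[Si](C)(C)CCl | starting material
12 | [(isopropoxydimethylsilyl)methyl]magnesium chloride | CC(C)O[Si](C)(C)C[Mg]Cl | intermediate (not isolated)
13 | 3-ethoxy-1-[(isopropoxydimethylsilyl)methyl]cyclohex-2-en-1-ol, racemic | CCOC1=CC(O)(C[Si](C)(C)OC(C)C)CCC1 | intermediate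
14 | 3-ethoxy-1-(hydroxymethyl)cyclohex-2-en-1-ol, racemic | CCOC1=CC(O)(CO)CCC1 | intermediate (not isolated)
15 | 3-(hydroxymethyl)cyclohex-2-en-1-one | O=C1C=C(CO)CCC1 | intermediate
16 | 3-(tert-butyldimethylsilyloxymethyl)cyclohex-2-en-1-one | O=C1C=C(CO[Si](C)(C)C(C)(C)C)CCC1 | intermediate
17 | tert-butyl bromoacetate | BrCC(=O)OC(C)(C)C | starting material
18 | tert-butyl iodoacetate | ICC(=O)OC(C)(C)C | intermediate
19 | (2,5-diisopropoxy-4-isopropyl-3-methoxyphenyl)lithium | [Li]c1cc(OC(C)C)c(C(C)C)c(OC)c1OC(C)C | intermediate (not isolated)
20 | (2,5-diisopropoxy-4-isopropyl-3-methoxyphenyl)dimethylaluminium | C[Al](C)c1cc(OC(C)C)c(C(C)C)c(OC)c1OC(C)C | intermediate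
21 | dimethylaluminium C4–C5 enolate of (R)-3-Ar-3-(tert-butyldimethylsilyloxymethyl)cyclohexanone | C[Al](C)OC1=C[C@](c2cc(OC(C)C)c(C(C)C)c(OC)c2OC(C)C)(CO[Si](C)(C)C(C)(C)C)CCC1 | intermediate (not isolated)
22 | lithium trimethylaluminate of the same enolate | [Li+].C[Al-](C)(C)OC1=C[C@](c2cc(OC(C)C)c(C(C)C)c(OC)c2OC(C)C)(CO[Si](C)(C)C(C)(C)C)CCC1 | intermediate (not isolated)
23 | tert-butyl 2-[(1R,2R)-2-Ar-2-(tert-butyldimethylsilyloxymethyl)-6-oxocyclohexyl]acetate | CC(C)(C)OC(=O)C[C@@H]1[C@](c2cc(OC(C)C)c(C(C)C)c(OC)c2OC(C)C)(CO[Si](C)(C)C(C)(C)C)CCCC1=O | intermediate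
24 | C4 methoxymethylidene compound (E/Z mixture) | CC(C)(C)OC(=O)C[C@@H]1[C@](c2cc(OC(C)C)c(C(C)C)c(OC)c2OC(C)C)(CO[Si](C)(C)C(C)(C)C)CCCC1=COC | intermediate
25 | C4 formyl compound (C4 epimers) | CC(C)(C)OC(=O)C[C@@H]1[C@](c2cc(OC(C)C)c(C(C)C)c(OC)c2OC(C)C)(CO[Si](C)(C)C(C)(C)C)CCCC1C=O | intermediate
26 | 4α-methyl-4β-formyl compound | CC(C)(C)OC(=O)C[C@@H]1[C@](c2cc(OC(C)C)c(C(C)C)c(OC)c2OC(C)C)(CO[Si](C)(C)C(C)(C)C)CCC[C@]1(C)C=O | intermediate
27 | 19,20-lactol (C19 anomers) | CC(C)(C)OC(=O)C[C@@H]1[C@@]2(c3cc(OC(C)C)c(C(C)C)c(OC)c3OC(C)C)CCC[C@]1(C)C(O)OC2 | intermediate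
28 | 19,20-lactone with tert-butyl acetate arm on C5 | CC(C)(C)OC(=O)C[C@@H]1[C@@]2(c3cc(OC(C)C)c(C(C)C)c(OC)c3OC(C)C)CCC[C@]1(C)C(=O)OC2 | intermediate
29 | 19,20-lactone C7 carboxylic acid | OC(=O)C[C@@H]1[C@@]2(c3cc(OC(C)C)c(C(C)C)c(OC)c3OC(C)C)CCC[C@]1(C)C(=O)OC2 | intermediate (not isolated)
30 | mixed trifluoroacetic anhydride of 29 | O=C(OC(=O)C(F)(F)F)C[C@@H]1[C@@]2(c3cc(OC(C)C)c(C(C)C)c(OC)c3OC(C)C)CCC[C@]1(C)C(=O)OC2 | intermediate (not isolated)
31 | 11,14-diisopropoxy-12-methoxy-7-oxoabieta-8,11,13-trien-19,20-olide | COc1c(OC(C)C)c2c(c(OC(C)C)c1C(C)C)C(=O)C[C@@H]1[C@]23CCC[C@]1(C)C(=O)OC3 | intermediate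
32 | (4S,5R,10R)-11,14-dihydroxy-12-methoxy-7-oxoabieta-8,11,13-trien-19,20-olide | COc1c(O)c2c(c(O)c1C(C)C)C(=O)C[C@@H]1[C@]23CCC[C@]1(C)C(=O)OC3 | target

**Step count and risks**

Total step count: 19. Longest linear sequence: 15 steps (steps 1–6 and 11–19).

Step 12. The ortho-alkoxylated aryl group may pass slowly from aluminium to copper, so that methyl transfer or an unselective background addition competes. The hindered aluminate next to the new quaternary carbon may also be protonated instead of alkylated, so that C5–C6 is not formed in the same flask. Fallback: setting out from 16 and 20, the conjugate addition would be run on its own and the aluminium enolate silylated (Me3SiOTf, THF, −78 °C) to the trimethylsilyl enol ether F1, which can be purified. MeLi (THF, 0 °C) would then release the regiodefined lithium enolate, which is alkylated with 18 in THF–DMPU at −78 → −20 °C, coming back to the route at 23.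

Step 15. The potassium aldehyde enolate is conformationally mobile and reacts at 0 °C, so facial selectivity at C4 may erode and O-methylation may compete. Fallback: setting out from 23, kinetic enolisation towards C3 and triflation (LiN(SiMe3)2, PhNTf2, THF, −78 °C) would give the C3–C4 enol triflate F2. Methoxycarbonylation (Pd(OAc)2, PPh3, CO, MeOH, Et3N, DMF) would give the unsaturated methyl ester F3. Dissolving-metal reductive methylation (Li, NH3–THF, −78 °C; MeI) would generate the lithium ester enolate regiospecifically, without base acting on the tert-butyl ester, and alkylate it cold from the α face to the 4α-methyl 4β-methoxycarbonyl diester F4. Desilylation (Bu4NF, THF) would let the C20 alkoxide close onto the methyl ester, coming back to the route at 28.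

Step 19. Once boron is held between O-11 and O-12, the hindered 12-methyl ether may also be cleaved on warming, and the free 11,14-hydroquinone may be oxidised by air during work-up. Fallback: setting out from 31, oxidative dealkylation ((NH4)2Ce(NO3)6, MeCN–H2O, 0 °C) would remove only the para-related isopropyl groups and give the 12-methoxy-11,14-quinone F5, in which the methoxy group is a stable vinylogous ester. Reduction with Na2S2O4 (EtOAc–H2O, argon) would then give 32.

**Further compounds**

F1 | step 12 | trimethylsilyl enol ether (C4–C5) of (R)-3-Ar-3-(tert-butyldimethylsilyloxymethyl)cyclohexanone | C[Si](C)(C)OC1=C[C@](c2cc(OC(C)C)c(C(C)C)c(OC)c2OC(C)C)(CO[Si](C)(C)C(C)(C)C)CCC1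
F2 | step 15 | C3–C4 enol triflate of 23 | CC(C)(C)OC(=O)C[C@@H]1[C@](c2cc(OC(C)C)c(C(C)C)c(OC)c2OC(C)C)(CO[Si](C)(C)C(C)(C)C)CCC=C1OS(=O)(=O)C(F)(F)F
F3 | step 15 | C3–C4 unsaturated C19 methyl ester | CC(C)(C)OC(=O)C[C@@H]1[C@](c2cc(OC(C)C)c(C(C)C)c(OC)c2OC(C)C)(CO[Si](C)(C)C(C)(C)C)CCC=C1C(=O)OC
F4 | step 15 | 4α-methyl 4β-methoxycarbonyl diester | CC(C)(C)OC(=O)C[C@@H]1[C@](c2cc(OC(C)C)c(C(C)C)c(OC)c2OC(C)C)(CO[Si](C)(C)C(C)(C)C)CCC[C@]1(C)C(=O)OC
F5 | step 19 | (4S,5R,10R)-12-methoxy-7,11,14-trioxoabieta-8,12-dien-19,20-olide | COC1C(=O)C2=C(C(=O)C=1C(C)C)C(=O)C[C@@H]1[C@]23CCC[C@]1(C)C(=O)OC3
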